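**Plan**
1. Locants follow eudesmane numbering, with primed numbers for myrcene (C-1′ is the CH2 end of its vinyl group). The retrosynthesis cuts C-2–C-3 of ring A together with C-5–C-1′ and its partner bond C-2–C-2′; in the forward sense all three close in one flask.
2. The enabling feature is the bicyclo[2.2.2]oct-5-en-2-one (C-1 to C-5, C-10, C-1′, C-2′) with quaternary C-10 beside the C-1 ketone. It is the retron of a cyclohexa-2,4-dienone cycloaddition, and that dienone is one dehydration away from a 2,3-seco keto-enal.
3. The seco skeleton comes from costunolide: Cope rearrangement of its 11,13-dihydro derivative gives the elemanolide, with ring B and the lactone complete. Its isopropenyl and vinyl groups are then oxidised to the enal and the methyl ketone.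
4. Ring order: ten-membered ring, then ring B with lactone (Cope), then ring A (aldol condensation), then the bicyclooctenone (cycloaddition).
5. Stereochemistry: C-6 and C-7 come from costunolide, C-11 from enolate protonation in step 1, C-10 from the chair Cope, and C-5, C-2 and C-2′ from the facial and endo selectivity of the cycloaddition.

Key step: step 6

Remark: costunolide and myrcene are taken as the commercial starting materials; the key step also forms C-2–C-2′, the partner bond of the cycloaddition.

**Step 1**
Reactants: 1 costunolide
Product: 2 11β,13-dihydrocostunolide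
Conditions: NaBH4, MeOH, 0 °C
Reagents that add atoms: none
Why: Conjugate hydride reduction of the α-methylene-γ-lactone, in which the lactone enolate should be protonated from the less hindered face so that the new methyl group is α (11S) as in the target, while the two trisubstituted ring alkenes are inert to borohydride.

**Step 2**
Reactants: 2 11β,13-dihydrocostunolide
Product: 3 saussurea lactone
Conditions: neat, 210 °C, argon, sealed tube
Reagents that add atoms: none
Why: Cope rearrangement ([3,3]-sigmatropic shift) of the (E,E)-cyclodeca-1,5-diene through the chair-like transition state breaks C-2–C-3 and forms C-5–C-10, so the fixed alkene geometries set C-10 (methyl β, vinyl α) and C-5 (H α), and relief of ring strain should drive it to the elemanolide.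

**Step 3**
Reactants: 3 saussurea lactone
Product: 4 elemanolide 2-substituted acrolein
Conditions: SeO2, 1,4-dioxane, 80 °C
Reagents that add atoms: selenium dioxide, O=[Se]=O
Why: Allylic oxidation by SeO2 (ene reaction, [2,3]-sigmatropic shift, then oxidation of the allylic alcohol) should attack the methyl group of the isopropenyl unit, because the vinyl group has no allylic hydrogen and the ring methine C-5–H is the slowest kind of allylic position.

**Step 4**
Reactants: 4 elemanolide 2-substituted acrolein
Product: 5 conjugated seco-enal
Conditions: RuHCl(CO)(PPh3)3 (5 mol %), PhMe, 90 °C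
Reagents that add atoms: none
Why: Alkene isomerisation by ruthenium hydride addition and β-hydride elimination should move the 1,1-disubstituted double bond to the tetrasubstituted, conjugated C-4=C-5 position (the vinyl group cannot migrate), with the flat formyl group rather than the methyl group taking the crowded position cis to C-10, which is the geometry the later ring closure needs.

**Step 5**
Reactants: 5 conjugated seco-enal
Product: 6 seco keto-enal
Conditions: PdCl2 (10 mol %), CuCl, O2 (1 atm), DMF/H2O 7:1, rt
Reagents that add atoms: water, O
Why: Tsuji–Wacker oxidation, in which only the monosubstituted vinyl group should bind palladium (the enal double bond is tetrasubstituted and electron-poor) and Markovnikov attack of water followed by β-hydride elimination gives the C-1 methyl ketone.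

**Step 6**
Reactants: 6 seco keto-enal; 7 myrcene
Product: 10 the target, via hydroxy ketone 8 (not isolated), via dienone 9 (not isolated)
Conditions: pyrrolidine (20 mol %), AcOH (20 mol %), myrcene (10 equiv), BHT, PhMe, 120 °C, sealed tube
Reagents that add atoms: none
Why: Pyrrolidinium acetate should condense the methyl ketone with the cis-disposed enal (enol or enamine addition to the iminium ion, 6-exo-trig closure of ring A, then loss of water), which forms C-2–C-3 and unveils the 6,6-disubstituted cyclohexa-2,4-dienone 9, a diene that cannot tautomerise to a phenol because C-10 is quaternary. Dienone 9 is trapped as it forms by the monosubstituted vinyl group of myrcene in an intermolecular [4+2] cycloaddition that forms C-5–C-1′ and C-2–C-2′ and closes the two new six-membered rings of the bicyclo[2.2.2]octenone in one concerted suprafacial event. The closest known reaction type is the Diels–Alder reaction of 6,6-disubstituted cyclohexa-2,4-dienones generated in situ (masked o-benzoquinone chemistry) with simple alkenes. C-5 and C-2 are set by the diene face that is attacked, expected to be the face of the angular methyl group because the other face is blocked by the C-9 methylene of ring B, and C-2′ is set by the endo transition state, which places the dienyl residue under the diene and so syn to the new C-3=C-4 bridge. Regiochemistry should follow from the large LUMO coefficient at C-5 of the dienone meeting the unsubstituted terminus of the vinyl group, and the vinyl group should win over the 1,1-disubstituted and trisubstituted alkenes of myrcene on steric grounds. Excess myrcene is there to suppress dimerisation of 9 and its use as a dienophile.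

**Compound list**
1 | costunolide, germacra-1(10)E,4E,11(13)-trien-12,6α-olide (7αH) | C/C/1=C\CC/C(=C/[C@@H]2[C@@H](CC1)C(=C)C(=O)O2)/C | starting material
2 | 11β,13-dihydrocostunolide, (11S)-germacra-1(10)E,4E-dien-12,6α-olide | C/C/1=C\CC/C(=C/[C@@H]2[C@@H](CC1)[C@H](C)C(=O)O2)/C | intermediate
3 | saussurea lactone, (11S)-elema-1,3-dien-12,6α-olide (5αH, 10β-methyl, 10α-vinyl) | C=C[C@]3(C)CC[C@H]2[C@H](C)C(=O)O[C@@H]2[C@H]3C(C)=C | intermediate
4 | (5αH,11S)-2,3-seco-eudesma-1,4(15)-dien-12,6α-olid-3-al (saussurea lactone with the isopropenyl methyl oxidised to CHO) | C=C[C@]3(C)CC[C@H]2[C@H](C)C(=O)O[C@@H]2[C@H]3C(=C)C=O | intermediate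
5 | (11S)-2,3-seco-eudesma-1,4-dien-12,6α-olid-3-al, C-4=C-5 (E), formyl group cis to C-10 | C=C[C@]3(C)CC[C@H]2[C@H](C)C(=O)O[C@@H]2/C3=C(\C)C=O | intermediate
6 | (11S)-1-oxo-2,3-seco-eudesm-4-en-12,6α-olid-3-al (C-1 methyl ketone, C-3 aldehyde, C-4=C-5 (E)) | CC(=O)[C@]3(C)CC[C@H]2[C@H](C)C(=O)O[C@@H]2/C3=C(\C)C=O | intermediate
7 | myrcene, 7-methyl-3-methylideneocta-1,6-diene | C=CC(=C)CCC=C(C)C | starting material
8 | (11S)-3-hydroxy-1-oxoeudesm-4-en-12,6α-olide, either epimer at C-3 | O=C1CC(O)C(C)=C3[C@@]1(C)CC[C@H]2[C@H](C)C(=O)O[C@@H]23 | intermediate
9 | (11S)-1-oxoeudesma-2,4-dien-12,6α-olide | O=C1C=CC(C)=C3[C@@]1(C)CC[C@H]2[C@H](C)C(=O)O[C@@H]23 | intermediate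
10 | (11S)-1-oxoeudesm-3-en-12,6α-olide bridged from C-2 to C-5 on the β face by C-2′–C-1′ of myrcene, the 6-methylhepta-1,5-dien-2-yl group on C-2′ syn to C-3=C-4 | C=C(CCC=C(C)C)[C@H]1C[C@@]23C(C)=C[C@@H]1C(=O)[C@]2(C)CC[C@H]1[C@H](C)C(=O)O[C@@H]13 | target

Total step count: 6
Longest linear sequence: 6

**Steps most likely to fail**

1. Step 6. The dienone may dimerise or act as a dienophile toward the diene of myrcene faster than it adds the unactivated vinyl group, and face selectivity may be poor. There is also a risk of epimerisation at C-6 by the amine through the dienamine. Fallback: starting from compound 6, the ring closure is done alone (pyrrolidinium acetate, CH2Cl2, rt) and dienone 9 is isolated. Compound 9 is then heated with the activated dienophile methyl vinyl ketone (PhMe, 80 °C), which should give the endo acetyl adduct F1 with the same regiochemistry. Kinetic enolisation of the methyl ketone (LiN(i-Pr)2, THF, −78 °C) and alkylation with prenyl bromide gives the homoprenyl ketone F2. Wittig methylenation (Ph3P=CH2, THF) comes back to the route at compound 10.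

2. Step 4. The ruthenium hydride may decarbonylate the aldehyde, the double-bond migration may stall, or the wrong alkene geometry may result. Fallback: starting from compound 4, conjugate transfer hydrogenation (Hantzsch ester, dibenzylammonium trifluoroacetate, THF) gives the saturated 2-methyl aldehyde F3. Enamine-mediated α-bromination (NBS, pyrrolidine cat., CH2Cl2) gives the tertiary α-bromo aldehyde F4. Dehydrobromination under equilibrating conditions (LiBr, Li2CO3, DMF, 120 °C) gives the tetrasubstituted enal and comes back to the route at compound 5.

3. Step 5. Water may attack the neopentylic vinyl group in the anti-Markovnikov sense, and the acidic medium may trigger premature ring closure of the product. Fallback: starting from compound 5, oxymercuration (Hg(OAc)2, THF/H2O) gives the organomercurial F5 with the hydroxyl group at C-1. Alkaline NaBH4 removes mercury and also reduces the aldehyde, giving the diol F6. Swern oxidation of both hydroxyl groups ((COCl)2, DMSO, Et3N, −78 °C) comes back to the route at compound 6.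

**Further compounds**
F1 | step 6 | acetyl adduct: compound 10 with an acetyl group in place of the dienyl group on C-2′ | CC(=O)[C@H]1C[C@@]23C(C)=C[C@@H]1C(=O)[C@]2(C)CC[C@H]1[C@H](C)C(=O)O[C@@H]13
F2 | step 6 | homoprenyl ketone: compound 10 with C=O in place of the C=CH2 of the side chain | CC(C)=CCCC(=O)[C@H]1C[C@@]23C(C)=C[C@@H]1C(=O)[C@]2(C)CC[C@H]1[C@H](C)C(=O)O[C@@H]13
F3 | step 4 | (5αH,11S)-2,3-seco-eudesm-1-en-12,6α-olid-3-al, both epimers at C-4 | C=C[C@]3(C)CC[C@H]2[C@H](C)C(=O)O[C@@H]2[C@H]3C(C)C=O
F4 | step 4 | 4-bromo derivative of F3, both epimers at C-4 | C=C[C@]3(C)CC[C@H]2[C@H](C)C(=O)O[C@@H]2[C@H]3C(C)(Br)C=O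
F5 | step 5 | 1-hydroxy-2-(acetoxymercurio) derivative of compound 5, both epimers at C-1 | CC(=O)O[Hg]CC(O)[C@]3(C)CC[C@H]2[C@H](C)C(=O)O[C@@H]2/C3=C(\C)C=O
F6 | step 5 | (11S)-1,3-dihydroxy-2,3-seco-eudesm-4-en-12,6α-olide, both epimers at C-1 | CC(O)[C@]3(C)CC[C@H]2[C@H](C)C(=O)O[C@@H]2/C3=C(\C)CO
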